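If a fixed share of the substrate lost turns into isomer of the product and the substrate falls at a steady pace, then isomer overtakes substrate at one time, and two chemists disputed that time before dusk, dawn and summer were run.

| flask | substrate | partner | remark | time |
|---|---|---|---|---|
| blue | 0.59 M | 1.7 equiv | run made earlier |  |
| green | 0.59 M | 2.6 equiv | run made earlier |  |
| grey | 0.29 M | 1.2 equiv | run made earlier |  |
| dusk | 0.59 M | 1.20 equiv |  | 6.0 min |
| dawn | 0.59 M | 1.20 equiv |  | 10 min |
| summer | 0.59 M | 1.20 equiv |  | 4.0 min |

| run | time / min | substrate / % | target / % | side product / % | isomer of the product / % |
|---|---|---|---|---|---|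
| blue | 0.250 | 98 | 0 | 3 | 2 |
| blue | 0.833 | 83 | 4 | 0 | 10 |
| blue | 1.33 | 81 | 6 | 2 | 16 |
| blue | 2.00 | 70 | 8 | 0 | 24 |
| blue | 3.00 | 59 | 13 | 4 | 33 |
| blue | 4.00 | 49 | 16 | 1 | 36 |
| green | 0.250 | 95 | 2 | 4 | 1 |
| green | 0.833 | 84 | 6 | 0 | 11 |
| green | 1.33 | 77 | 6 | 1 | 16 |
| green | 2.00 | 68 | 10 | 0 | 23 |
| green | 3.00 | 52 | 15 | 1 | 34 |
| green | 4.00 | 44 | 15 | 0 | 41 |
| grey | 0.333 | 98 | 0 | 1 | 2 |
| grey | 0.667 | 92 | 0 | 0 | 8 |
| grey | 1.00 | 89 | 0 | 0 | 7 |
| grey | 2.00 | 75 | 11 | 0 | 19 |
| grey | 4.00 | 58 | 10 | 2 | 26 |

(readings scatter by 2 percentage points)

- in percentages every species weighs as the substrate in it: one side product counts as two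
- steps that have been proposed: substrate <-> tight pair; tight pair <-> loose pair; partner + tight pair -> target; partner + loose pair -> isomer of the product; loose pair -> decomposed reagent; substrate -> decomposition product; substrate + loose pair -> side product

- which of these there is most of at the end, counted by the substrate in it, dusk (isomer of the product / target / side product / substrate)
- which of these there is most of at the end, counted by the substrate in it, dawn (isomer of the product / target / side product / substrate)
- which of these there is most of at the end, counted by the substrate in it, summer (isomer of the product / target / side product / substrate)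
- final amount of the leader among these, as a percentage of the substrate charged, in dusk
- final amount of the leader among these, as a percentage of the substrate charged, in dawn
- final amount of the leader among these, as a percentage of the substrate charged, in summer

Both take the loss coefficient as the logarithm of charged over remaining substrate, divided by the time, and the isomer share as isomer gained per substrate lost, so that isomer equals substrate once the substrate stands at the share over one plus the share.

The first chemist counts partner in molarity. The last readings of blue and green give a share of 72.0 %, hence a crossing level of 41.8 %. Dusk's partner charge of 0.708 M lies above grey's 0.348 M and below blue's 1.00 M, and those runs show coefficients of 0.136 /min and 0.178 /min, each already an average over its own falling partner, so she interpolates 0.159 /min. Her crossing time, the moment at which isomer overtakes substrate, reckoned as the logarithm of one over the crossing level divided by the loss coefficient, is 5.47 min, earlier than dusk's 6.0 min. She therefore commits to isomer at 44.3 % in dusk against substrate at 38.5 %, isomer at 57.3 % in dawn, and substrate at 52.9 % in summer.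

The second chemist counts equivalents: grey carries the 1.2 equiv of dusk, so he takes grey whole. Its last reading gives a share of 61.9 %, a crossing level of 38.2 % and, with grey's coefficient, a crossing at 7.06 min, later than dusk's time, so he keeps substrate ahead in dusk at 44.2 %.

The forecast took his side in dusk by a reckoning of its own, with other numbers: substrate at 40 % in dusk, isomer of the product at 47 % in dawn and substrate at 53 % in summer, with the words “Dusk is nearly a tie, leaning slightly to substrate.”

In dusk isomer of the product leads with 43.5 % over substrate at 37.4 %, in dawn isomer of the product leads with 54.7 %, and in summer substrate leads with 50.8 %.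

    substrate ⇌ tight pair (K = 0.00390, k = 0.00380 /s)
    tight pair ⇌ loose pair (K = 3.00, k = 130 /s)
    partner + tight pair → target (k = 1.40 /M/s)
    partner + loose pair → isomer of the product (k = 1.20 /M/s)
    loose pair → decomposed reagent (k = 0.0130 /s)
    substrate → decomposition product (k = 4.60 × 10⁻⁶ /s)
    substrate + loose pair → side product (k = 0.0110 /M/s)

In dawn at 2.90 min, partner is used by the loose pair on the way to isomer 2.5 times as fast as by the tight pair on the way to target, a selectivity factor of isomer over target at that moment. Dusk, at 6.0 min, lies past the crossing time of 5.47 min, and there isomer stands ahead. The second chemist's answer, substrate ahead, holds at earlier times: summer at 4.0 min shows substrate 50.8 % against isomer 34.2 %, and the flask of dawn read at 2.5 min holds substrate 64.8 % against isomer 24.4 %.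

Readings and results were generated by integration with constants of no real substance; noise was put on by code.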